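**Plan**
- Retrosynthesis: the aryl–acyl bond C4–C4a of ring C is cut first. This leads to the isomeric 4-aryloxy-3,4-dihydrocoumarin 20, in which C4 is held as the lactone (aryl ester) of the ring B 2'-OH. Next the lactone C4–O2' is opened and C4 is taken back to a vinyl carbon; then the ether bond C2–O1 is cut (phenol 4 + cinnamyl carbonate 12), then the C2=C3 alkene (Wittig), the formyl, pyran and C-prenyl bonds.
- Forward order: the pyran ring of the chromene is made first, then the C2–O1 ether, then the temporary lactone ring. Ring C is closed last, by an O-to-C acyl shift that turns 20 into the target with no protecting group and no co-product.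
- Enabling feature: ring B carries its OH at C2', ortho to C1', so C4 can be stored as a six-membered aryl ester. Ring A is a phloroglucinol whose C4a is ortho to O1 and O5 and para to O7, a strongly nucleophilic carbon placed for a six-membered closure onto that ester carbon.
- Stereochemistry: C2 (S) is set once, by ligand control in the iridium-catalysed allylic etherification (step 9); no later step breaks a bond at C2.

Key step: step 13

Assumption: the (Sa,Sc,Sc) antipode of the phosphoramidite ligand is taken to be the one that gives the (S)-ether 14; should the first run show the opposite sense of induction, the (Ra,Rc,Rc) ligand is used instead.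

**Route**

Step 1
Reactants: 1 phloroglucinol; 2 prenyl bromide
Product: 3 2-(3-methylbut-2-enyl)benzene-1,3,5-triol
Conditions: 1 (3 equiv), 2 (1 equiv), DBU (1 equiv), THF, 0 °C → rt
Reagents that add atoms: none
Why: C-alkylation of the ambident phloroglucinol anion by a soft allylic bromide; the three ring CH positions are equivalent and the excess of 1 should hold back double prenylation.

Step 2
Reactants: 3 2-(3-methylbut-2-enyl)benzene-1,3,5-triol
Product: 4 2-(3-methylbut-2-enyl)-3,5-bis(triisopropylsilyloxy)phenol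
Conditions: i-Pr3SiCl (2.1 equiv), imidazole, DMF, 0 °C → rt
Reagents that add atoms: triisopropylsilyl chloride, CC(C)[Si](Cl)(C(C)C)C(C)C
Why: Sterically controlled silyl ether formation: the unhindered para OH should react first and either of the two equivalent ortho OH groups second, which leaves one OH next to the prenyl group free.

Step 3
Reactants: 5 resorcinol; 6 3-methylbut-2-enal
Product: 7 2,2-dimethyl-2H-chromen-7-ol
Conditions: pyridine, 140 °C (sealed tube)
Reagents that add atoms: none
Why: 2H-chromene annulation (Knoevenagel-type condensation at C4 of resorcinol, then oxa-6π electrocyclisation); C4, para to one OH and unhindered, should be the preferred site, which gives the 7-hydroxy isomer.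

Step 4
Reactants: 7 2,2-dimethyl-2H-chromen-7-ol
Product: 8 7-hydroxy-2,2-dimethyl-2H-chromene-6-carbaldehyde
Conditions: MgCl2, Et3N, (CH2O)n, MeCN, reflux
Reagents that add atoms: formaldehyde (from paraformaldehyde), C=O
Why: Magnesium-phenoxide-directed ortho-formylation (Casnati–Skattebøl reaction); of the two ortho positions, C6 (para to the ring oxygen) should react rather than C8, which is flanked by both oxygens.

Step 5
Reactants: 8 7-hydroxy-2,2-dimethyl-2H-chromene-6-carbaldehyde
Product: 9 2,2-dimethyl-7-(triisopropylsilyloxy)-2H-chromene-6-carbaldehyde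
Conditions: i-Pr3SiOTf, 2,6-lutidine, CH2Cl2, 0 °C
Reagents that add atoms: triisopropylsilyl trifluoromethanesulfonate, CC(C)[Si](OS(=O)(=O)C(F)(F)F)(C(C)C)C(C)C
Why: Standard silylation; the reactive silyl triflate overcomes the hydrogen bond of the salicylaldehyde OH.

Step 6
Reactants: 9 2,2-dimethyl-7-(triisopropylsilyloxy)-2H-chromene-6-carbaldehyde
Product: 10 ethyl (E)-3-[2,2-dimethyl-7-(triisopropylsilyloxy)-2H-chromen-6-yl]prop-2-enoate
Conditions: Ph3P=CHCO2Et, toluene, 60 °C
Reagents that add atoms: ethyl (triphenylphosphoranylidene)acetate, CCOC(=O)C=P(c1ccccc1)(c1ccccc1)c1ccccc1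
Why: Wittig olefination with a stabilised ylide under neutral conditions should give the (E)-cinnamate.

Step 7
Reactants: 10 ethyl (E)-3-[2,2-dimethyl-7-(triisopropylsilyloxy)-2H-chromen-6-yl]prop-2-enoate
Product: 11 (E)-3-[2,2-dimethyl-7-(triisopropylsilyloxy)-2H-chromen-6-yl]prop-2-en-1-ol
Conditions: i-Bu2AlH (2.2 equiv), CH2Cl2, −78 °C; aq. potassium sodium tartrate (KNaC4H4O6)
Reagents that add atoms: none
Why: 1,2-Reduction of the enoate at low temperature gives the allylic alcohol and leaves the aryl silyl ether and the chromene alkene alone.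

Step 8
Reactants: 11 (E)-3-[2,2-dimethyl-7-(triisopropylsilyloxy)-2H-chromen-6-yl]prop-2-en-1-ol
Product: 12 methyl (E)-3-[2,2-dimethyl-7-(triisopropylsilyloxy)-2H-chromen-6-yl]prop-2-enyl carbonate
Conditions: ClCO2Me, pyridine, CH2Cl2, 0 °C
Reagents that add atoms: methyl chloroformate, COC(=O)Cl
Why: Acylation of the primary allylic alcohol installs the carbonate leaving group needed for ionisation by iridium.

Step 9
Reactants: 4 2-(3-methylbut-2-enyl)-3,5-bis(triisopropylsilyloxy)phenol; 12 methyl (E)-3-[2,2-dimethyl-7-(triisopropylsilyloxy)-2H-chromen-6-yl]prop-2-enyl carbonate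
Product: 14 (S)-6-{1-[2-(3-methylbut-2-enyl)-3,5-bis(triisopropylsilyloxy)phenoxy]prop-2-enyl}-2,2-dimethyl-7-(triisopropylsilyloxy)-2H-chromene, via lithium aryloxide 13 (not isolated)
Conditions: 4, n-BuLi, THF, 0 °C; then 12, [Ir(cod)Cl]2 (2 mol %), (Sa,Sc,Sc)-binaphthol-derived N,N-bis(1-phenylethyl)phosphoramidite (4 mol %, pre-activated with n-PrNH2), THF, rt → 40 °C
Reagents that add atoms: none
Why: Iridium-catalysed enantioselective allylic etherification with an alkali aryloxide: the aryloxide attacks the aryl-substituted terminus of the (π-allyl)iridium complex (branched selectivity) on the face fixed by the cyclometalated phosphoramidite, which sets C2 as (S).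

Step 10
Reactants: 14 (S)-6-{1-[2-(3-methylbut-2-enyl)-3,5-bis(triisopropylsilyloxy)phenoxy]prop-2-enyl}-2,2-dimethyl-7-(triisopropylsilyloxy)-2H-chromene
Product: 16 (S)-3-[2,2-dimethyl-7-(triisopropylsilyloxy)-2H-chromen-6-yl]-3-[2-(3-methylbut-2-enyl)-3,5-bis(triisopropylsilyloxy)phenoxy]propan-1-ol, via alkylborane 15 (not isolated)
Conditions: 9-BBN, THF, 0 °C → rt; then H2O2, aq. NaOAc, 0 °C → rt
Reagents that add atoms: hydrogen peroxide, OO
Why: Hydroboration–oxidation: 9-BBN should add anti-Markovnikov to the terminal vinyl group far faster than to the trisubstituted prenyl alkene or the hindered cis-disubstituted chromene alkene; buffered peroxide spares the silyl ethers and C2 is untouched.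

Step 11
Reactants: 16 (S)-3-[2,2-dimethyl-7-(triisopropylsilyloxy)-2H-chromen-6-yl]-3-[2-(3-methylbut-2-enyl)-3,5-bis(triisopropylsilyloxy)phenoxy]propan-1-ol
Product: 18 (S)-3-[2,2-dimethyl-7-(triisopropylsilyloxy)-2H-chromen-6-yl]-3-[2-(3-methylbut-2-enyl)-3,5-bis(triisopropylsilyloxy)phenoxy]propanoic acid, via aldehyde 17 (not isolated)
Conditions: TEMPO (0.2 equiv), PhI(OAc)2 (2.2 equiv), MeCN/H2O, rt
Reagents that add atoms: water, O
Why: Oxoammonium-catalysed oxidation of the primary alcohol through the aldehyde hydrate to the acid; the mildly acidic medium should not trigger β-elimination of the aryloxide and the alkenes are not touched.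

Step 12
Reactants: 18 (S)-3-[2,2-dimethyl-7-(triisopropylsilyloxy)-2H-chromen-6-yl]-3-[2-(3-methylbut-2-enyl)-3,5-bis(triisopropylsilyloxy)phenoxy]propanoic acid
Product: 20 (S)-4-[3,5-dihydroxy-2-(3-methylbut-2-enyl)phenoxy]-8,8-dimethyl-3,4-dihydro-2H,8H-pyrano[3,2-g]chromen-2-one, via trihydroxy acid 19 (not isolated)
Conditions: n-Bu4NF (3.5 equiv), AcOH (3.5 equiv), THF, 0 °C; extractive work-up; then EDC·HCl, CH2Cl2/THF (0.01 M), 0 °C → rt
Reagents that add atoms: none
Why: Fluoride cleaves the three aryl silyl ethers and carbodiimide activation then closes the only strain-free lactone, the six-membered one onto the 2'-OH (the ring A hydroxyls could only form rings of eight or more members); C2 is untouched.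

Step 13
Reactants: 20 (S)-4-[3,5-dihydroxy-2-(3-methylbut-2-enyl)phenoxy]-8,8-dimethyl-3,4-dihydro-2H,8H-pyrano[3,2-g]chromen-2-one
Product: 22 (2S)-5,7-dihydroxy-2-(7-hydroxy-2,2-dimethyl-2H-chromen-6-yl)-8-(3-methylbut-2-enyl)-2,3-dihydro-4H-chromen-4-one, via magnesium phenolate 21 (not isolated)
Conditions: MgCl2 (2.5 equiv), Et3N (2.5 equiv), MeCN/THF (0.002 M), 0 °C → rt; pH 5 buffer quench
Reagents that add atoms: none
Why: Proposed new method: MgCl2/Et3N converts the ring A hydroxyl that becomes O5 into a chloromagnesium phenolate whose metal also binds the lactone carbonyl, so the ortho carbon C4a attacks the aryl-ester carbon C4 through a six-membered chelate; the tetrahedral intermediate expels the ring B 2'-aryloxide and the dienone tautomerises to the chelated 5-hydroxy-4-ketone. The closest known reaction types are ortho C–C bond formation of magnesium phenolates with carbonyl electrophiles (the formylation of step 4, ortho-acylation of halomagnesium phenolates with acid chlorides), MgCl2/Et3N C-acylation of soft enolates, and the Fries and enol-ester-to-triketone O-to-C acyl shifts. Ring C closes in a 6-exo-trig mode while the temporary lactone ring opens, so the step is an isomerisation with the aryl ester → hydrogen-bonded aryl ketone change as driving force. No stereocentre is formed, and C2 stays (S) because none of its bonds is broken. The step needs C- over O-acylation and intra- over intermolecular transfer: only C4a can reach the ester carbon through a six-membered transition state (O5 would need an eight-membered ring, O7 and C6 cannot reach), and high dilution disfavours intermolecular transfer. It also needs acyl transfer to outrun β-elimination of the aryloxide and ring-opening of the product to the chalcone, which the weak amine base, the Et3NH+ buffer and the low temperature are meant to secure.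

**Compound list**
1 | phloroglucinol | Oc1cc(O)cc(O)c1 | starting material
2 | prenyl bromide (1-bromo-3-methylbut-2-ene) | CC(C)=CCBr | starting material
3 | 2-(3-methylbut-2-enyl)benzene-1,3,5-triol | CC(C)=CCc1c(O)cc(O)cc1O | intermediate
4 | 2-(3-methylbut-2-enyl)-3,5-bis(triisopropylsilyloxy)phenol | CC(C)=CCc1c(O)cc(O[Si](C(C)C)(C(C)C)C(C)C)cc1O[Si](C(C)C)(C(C)C)C(C)C | intermediate
5 | resorcinol | Oc1cccc(O)c1 | starting material
6 | 3-methylbut-2-enal | CC(C)=CC=O | starting material
7 | 2,2-dimethyl-2H-chromen-7-ol | CC1(C)C=Cc2ccc(O)cc2O1 | intermediate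
8 | 7-hydroxy-2,2-dimethyl-2H-chromene-6-carbaldehyde | CC1(C)C=Cc2cc(C=O)c(O)cc2O1 | intermediate
9 | 2,2-dimethyl-7-(triisopropylsilyloxy)-2H-chromene-6-carbaldehyde | CC1(C)C=Cc2cc(C=O)c(O[Si](C(C)C)(C(C)C)C(C)C)cc2O1 | intermediate
10 | ethyl (E)-3-[2,2-dimethyl-7-(triisopropylsilyloxy)-2H-chromen-6-yl]prop-2-enoate | CCOC(=O)/C=C/c1cc2c(cc1O[Si](C(C)C)(C(C)C)C(C)C)OC(C)(C)C=C2 | intermediate
11 | (E)-3-[2,2-dimethyl-7-(triisopropylsilyloxy)-2H-chromen-6-yl]prop-2-en-1-ol | OC/C=C/c1cc2c(cc1O[Si](C(C)C)(C(C)C)C(C)C)OC(C)(C)C=C2 | intermediate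
12 | methyl (E)-3-[2,2-dimethyl-7-(triisopropylsilyloxy)-2H-chromen-6-yl]prop-2-enyl carbonate | COC(=O)OC/C=C/c1cc2c(cc1O[Si](C(C)C)(C(C)C)C(C)C)OC(C)(C)C=C2 | intermediate
13 | lithium 2-(3-methylbut-2-enyl)-3,5-bis(triisopropylsilyloxy)phenolate | [Li+].CC(C)=CCc1c([O-])cc(O[Si](C(C)C)(C(C)C)C(C)C)cc1O[Si](C(C)C)(C(C)C)C(C)C | intermediate
14 | (S)-6-{1-[2-(3-methylbut-2-enyl)-3,5-bis(triisopropylsilyloxy)phenoxy]prop-2-enyl}-2,2-dimethyl-7-(triisopropylsilyloxy)-2H-chromene | C=C[C@H](Oc1cc(O[Si](C(C)C)(C(C)C)C(C)C)cc(O[Si](C(C)C)(C(C)C)C(C)C)c1CC=C(C)C)c1cc2c(cc1O[Si](C(C)C)(C(C)C)C(C)C)OC(C)(C)C=C2 | intermediate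
15 | (S)-9-{3-[2,2-dimethyl-7-(triisopropylsilyloxy)-2H-chromen-6-yl]-3-[2-(3-methylbut-2-enyl)-3,5-bis(triisopropylsilyloxy)phenoxy]propyl}-9-borabicyclo[3.3.1]nonane | B1(CC[C@H](Oc2cc(O[Si](C(C)C)(C(C)C)C(C)C)cc(O[Si](C(C)C)(C(C)C)C(C)C)c2CC=C(C)C)c2cc3c(cc2O[Si](C(C)C)(C(C)C)C(C)C)OC(C)(C)C=C3)C2CCCC1CCC2 | intermediate
16 | (S)-3-[2,2-dimethyl-7-(triisopropylsilyloxy)-2H-chromen-6-yl]-3-[2-(3-methylbut-2-enyl)-3,5-bis(triisopropylsilyloxy)phenoxy]propan-1-ol | OCC[C@H](Oc1cc(O[Si](C(C)C)(C(C)C)C(C)C)cc(O[Si](C(C)C)(C(C)C)C(C)C)c1CC=C(C)C)c1cc2c(cc1O[Si](C(C)C)(C(C)C)C(C)C)OC(C)(C)C=C2 | intermediate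
17 | (S)-3-[2,2-dimethyl-7-(triisopropylsilyloxy)-2H-chromen-6-yl]-3-[2-(3-methylbut-2-enyl)-3,5-bis(triisopropylsilyloxy)phenoxy]propanal | O=CC[C@H](Oc1cc(O[Si](C(C)C)(C(C)C)C(C)C)cc(O[Si](C(C)C)(C(C)C)C(C)C)c1CC=C(C)C)c1cc2c(cc1O[Si](C(C)C)(C(C)C)C(C)C)OC(C)(C)C=C2 | intermediate
18 | (S)-3-[2,2-dimethyl-7-(triisopropylsilyloxy)-2H-chromen-6-yl]-3-[2-(3-methylbut-2-enyl)-3,5-bis(triisopropylsilyloxy)phenoxy]propanoic acid | OC(=O)C[C@H](Oc1cc(O[Si](C(C)C)(C(C)C)C(C)C)cc(O[Si](C(C)C)(C(C)C)C(C)C)c1CC=C(C)C)c1cc2c(cc1O[Si](C(C)C)(C(C)C)C(C)C)OC(C)(C)C=C2 | intermediate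
19 | (S)-3-[3,5-dihydroxy-2-(3-methylbut-2-enyl)phenoxy]-3-(7-hydroxy-2,2-dimethyl-2H-chromen-6-yl)propanoic acid | OC(=O)C[C@H](Oc1cc(O)cc(O)c1CC=C(C)C)c1cc2c(cc1O)OC(C)(C)C=C2 | intermediate
20 | (S)-4-[3,5-dihydroxy-2-(3-methylbut-2-enyl)phenoxy]-8,8-dimethyl-3,4-dihydro-2H,8H-pyrano[3,2-g]chromen-2-one | O=C1C[C@H](Oc2cc(O)cc(O)c2CC=C(C)C)c2cc3C=CC(C)(C)Oc3cc2O1 | intermediate
21 | chloromagnesium 5-phenolate of 20 (phenolate at the ring A oxygen that becomes O5) | O=C1C[C@H](Oc2cc([O-])cc(O)c2CC=C(C)C)c2cc3C=CC(C)(C)Oc3cc2O1.[Mg+2].[Cl-] | intermediate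
22 | (2S)-5,7-dihydroxy-2-(7-hydroxy-2,2-dimethyl-2H-chromen-6-yl)-8-(3-methylbut-2-enyl)-2,3-dihydro-4H-chromen-4-one (CNP0150213.1) | CC(C)=CCc1c(O)cc(O)c2c1O[C@H](c1cc3c(cc1O)OC(C)(C)C=C3)CC2=O | target

**Step count and risks**
Total: 13 steps. Longest linear sequence: 11 steps (steps 3–13, from resorcinol).

Most likely to fail:

1. Step 13 (proposed new method). β-Elimination of the ring A aryloxide from the lactone (retro-oxa-Michael, giving the coumarin and the phenol) may outrun the acyl shift. The product may also lose enantiomeric purity by reversible ring-opening to the chalcone, and intermolecular transacylation may give oligomers. The fallback uses known chemistry, sets out from 18 and returns at 22. Acid 18 is converted with 1-chloro-N,N,2-trimethylprop-1-en-1-amine (CH2Cl2, 0 °C) into the acid chloride F1. This is closed by a classical intramolecular Friedel–Crafts acylation (SnCl4, CH2Cl2, −78 °C) onto the silyl-protected ring A to give the tris-silylated flavanone F2. n-Bu4NF/AcOH (THF, 0 °C) then cleaves the three silyl ethers to give 22.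

2. Step 9. The electron-rich branched ether may re-ionise on iridium, with erosion of enantiomeric purity and drift to the linear ether. The ortho-silyloxy group may slow ionisation of the carbonate, and C-allylation of the aryloxide may compete. The fallback fixes the stereocentre before the C–O bond is made, sets out from 9 and returns at 14. Aldehyde 9 is treated with CH2=CHMgBr to give the racemic allylic alcohol F3, which MnO2 oxidises to the aryl vinyl ketone F4. Corey–Bakshi–Shibata reduction ((R)-2-methyl-oxazaborolidine, BH3·SMe2, aryl as the large group) should give the (S)-alcohol F5, and ClCO2Me/pyridine the (S)-methyl carbonate F6. Stereoretentive rhodium-catalysed allylic etherification (RhCl(PPh3)3, P(OMe)3, copper aryloxide made from 4, LiN(SiMe3)2 and CuI, THF, 0 °C) then gives 14.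

3. Step 2. Silylation may go to both ortho hydroxyls or to all three, which would lower the supply of 4 and, with the wrong free hydroxyl, lead into the 6-prenyl series. The fallback reverses the order of silylation and prenylation, sets out from 1 and returns at 4. Phloroglucinol 1 is silylated (i-Pr3SiCl, 2 equiv, imidazole, DMF) to 3,5-bis(triisopropylsilyloxy)phenol F7; all hydroxyls of 1 are equivalent, so only the degree of silylation has to be controlled. The sodium phenoxide of F7 (NaH, toluene) is then C-prenylated with 2 at an ortho position (ortho-C-alkylation of a phenoxide ion pair in a non-polar solvent) to give 4. Both ortho positions are equivalent and the para position is shielded by two silyloxy groups.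

**Further compounds**
F1 | step 13 | (S)-3-[2,2-dimethyl-7-(triisopropylsilyloxy)-2H-chromen-6-yl]-3-[2-(3-methylbut-2-enyl)-3,5-bis(triisopropylsilyloxy)phenoxy]propanoyl chloride | ClC(=O)C[C@H](Oc1cc(O[Si](C(C)C)(C(C)C)C(C)C)cc(O[Si](C(C)C)(C(C)C)C(C)C)c1CC=C(C)C)c1cc2c(cc1O[Si](C(C)C)(C(C)C)C(C)C)OC(C)(C)C=C2
F2 | step 13 | (2S)-2-[2,2-dimethyl-7-(triisopropylsilyloxy)-2H-chromen-6-yl]-8-(3-methylbut-2-enyl)-5,7-bis(triisopropylsilyloxy)-2,3-dihydro-4H-chromen-4-one | CC(C)=CCc1c(O[Si](C(C)C)(C(C)C)C(C)C)cc(O[Si](C(C)C)(C(C)C)C(C)C)c2c1O[C@H](c1cc3c(cc1O[Si](C(C)C)(C(C)C)C(C)C)OC(C)(C)C=C3)CC2=O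
F3 | step 9 | racemic 1-[2,2-dimethyl-7-(triisopropylsilyloxy)-2H-chromen-6-yl]prop-2-en-1-ol | C=CC(O)c1cc2c(cc1O[Si](C(C)C)(C(C)C)C(C)C)OC(C)(C)C=C2
F4 | step 9 | 1-[2,2-dimethyl-7-(triisopropylsilyloxy)-2H-chromen-6-yl]prop-2-en-1-one | C=CC(=O)c1cc2c(cc1O[Si](C(C)C)(C(C)C)C(C)C)OC(C)(C)C=C2
F5 | step 9 | (S)-1-[2,2-dimethyl-7-(triisopropylsilyloxy)-2H-chromen-6-yl]prop-2-en-1-ol | C=C[C@H](O)c1cc2c(cc1O[Si](C(C)C)(C(C)C)C(C)C)OC(C)(C)C=C2
F6 | step 9 | (S)-1-[2,2-dimethyl-7-(triisopropylsilyloxy)-2H-chromen-6-yl]prop-2-enyl methyl carbonate | C=C[C@H](OC(=O)OC)c1cc2c(cc1O[Si](C(C)C)(C(C)C)C(C)C)OC(C)(C)C=C2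
F7 | step 2 | 3,5-bis(triisopropylsilyloxy)phenol | Oc1cc(O[Si](C(C)C)(C(C)C)C(C)C)cc(O[Si](C(C)C)(C(C)C)C(C)C)c1
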